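**Retrosynthetic overview**
1. The senecioate and the side chain come last. The C2 ester is made from the C2 alcohol. The C9–C11 bond is made by Negishi coupling of a ring-B dienyl triflate (from the C9 enone) with a C11–C16 alkylzinc whose C13 centre comes from a Sharpless epoxidation. A 1,4-hydrogenation then gives the C7=C8 alkene and C9–H.
2. The C2 acetate comes from a C2 acetyl group (Baeyer–Villiger, retention). The C1 methylene comes from a C1 carbinol (Barton–McCombie).
3. Ring A is disconnected at C1–C2 and C3–C4. The two-carbon unit C2–C3 is methyl vinyl ketone. The four-atom unit C1–C10–C5–C4 is a formyl group on C10 and an isopropenyl group on C5 of a cyclohexenone. Iron-hydride hydrogen-atom transfer, Giese addition and aldol closure join them in one operation.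
4. Enabling feature: in ring A the gem-dimethyl quaternary carbon C4 and the methylene C1 hang on the two ring-fusion atoms C5 and C10. C4 can therefore arise from the tertiary radical of an isopropenyl group and C1 from an aldehyde on the neighbouring quaternary carbon, while C2 carries the oxygen that an acyl group can become.
5. Ring order: ring B is bought as (S)-carvone (C5 stereocentre, C8 methyl, C7=C8 alkene and C9 carbonyl in place), ring A is closed in the key step, and the side chain is attached afterwards.

Key step: step 4

Remark: labdane numbering (C1–C20) is used for all intermediates. The target is an ent-labdane, so ring B is taken from (S)-(+)-carvone. The C1 carbinol configuration drawn in 7 and 8 is the expected one and has no consequence, because C1 becomes CH2 in step 6.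

Step 1
Reactants: 1 (S)-(+)-carvone
Product: 2 (5S,6R)-2,6-dimethyl-5-(prop-1-en-2-yl)cyclohex-2-en-1-one (trans-6-methylcarvone; any cis epimer is carried along)
Conditions: LiN(iPr)2, THF, −78 °C; MeI, −78 to 0 °C
Reagents that add atoms: iodomethane, CI
Why: Kinetic α′-deprotonation of the cross-conjugated enone and enolate methylation install the future C20 methyl on C10; the new centre forms mainly trans to the isopropenyl group, but its configuration is immaterial because C10 is enolised again in step 2.

Step 2
Reactants: 2 trans-6-methylcarvone
Product: 3 (5R,6S)-6-(hydroxymethyl)-2,6-dimethyl-5-(prop-1-en-2-yl)cyclohex-2-en-1-one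
Conditions: LiN(iPr)2, THF, −78 °C; CH2O (gas, from cracked paraformaldehyde), −78 °C; AcOH quench at −78 °C
Reagents that add atoms: formaldehyde, C=O
Why: Aldol addition of the tetrasubstituted lithium enolate to monomeric formaldehyde; the electrophile should approach anti to the C5 isopropenyl group (held pseudo-axial by A(1,2) strain), so the quaternary C10 carries CH2OH trans and CH3 cis to isopropenyl.

Step 3
Reactants: 3 hydroxymethyl ketone
Product: 4 (1S,6R)-1,3-dimethyl-2-oxo-6-(prop-1-en-2-yl)cyclohex-3-ene-1-carbaldehyde
Conditions: Dess–Martin periodinane, NaHCO3, CH2Cl2, 0 °C to rt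
Reagents that add atoms: none
Why: Dess–Martin oxidation of the neopentyl primary alcohol under buffered, non-basic conditions should avoid retro-aldol loss of formaldehyde and retro-Claisen cleavage of the non-enolisable β-keto aldehyde.

Step 4
Reactants: 4 keto aldehyde; 5 methyl vinyl ketone (but-3-en-2-one)
Product: 7 7-acetyl-8-hydroxy-2,5,5,8a-tetramethyl-4a,5,6,7,8,8a-hexahydronaphthalen-1(4H)-one (trans-fused; C1 hydroxyl axial; C2 acetyl equatorial), via iron enolate 6 (not isolated)
Conditions: Fe(acac)3 (0.3 equiv), PhSiH3 (2.5 equiv), 5 (3 equiv), EtOH/ethylene glycol 5:1, 0 °C to rt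
Reagents that add atoms: none
Why: An iron hydride formed from Fe(acac)3 and PhSiH3 transfers a hydrogen atom to the CH2 terminus of the isopropenyl group, the tertiary C4 radical adds to the β-carbon of methyl vinyl ketone (C3–C4 bond and gem-dimethyl quaternary carbon), and the resulting α-keto radical is reduced by divalent iron to an iron enolate that attacks the C1 aldehyde (C1–C2 bond). The closest known reaction type is the iron-hydride-initiated radical–polar crossover annulation (Giese addition then aldol) of γ,δ-unsaturated aldehydes with enones. Ring A closes by a 6-exo-trig (enolexo) aldol, and the ring fusion must be trans because the C1 and C4 arms already stand trans on C10 and C5. C2 is set under substrate control: in the chair transition state the acetyl group takes the equatorial position away from the syn-axial C4 and C10 methyl groups, which is also the thermodynamic, epimerisable arrangement; the C1 carbinol is expected axial through the iron chelate and is removed in step 6. The step needs hydrogen-atom transfer to the electron-neutral 1,1-disubstituted alkene instead of the electron-poor enone alkene, and aldol at the aldehyde instead of the C9 ketone; the first is secured by polarity and sterics, the second by the higher electrophilicity of the formyl group and by the fused, not bridged, ring that results.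

Step 5
Reactants: 7 hydroxy diketone
Product: 8 O-phenyl thionocarbonate of 7 at the C1 oxygen
Conditions: PhOC(S)Cl, pyridine, DMAP (cat.), CH2Cl2, 0 °C to rt
Reagents that add atoms: O-phenyl chlorothionoformate, S=C(Cl)Oc1ccccc1
Why: Acylation of the hindered secondary alcohol under nucleophilic catalysis gives the thionocarbonate for radical deoxygenation (first half of a Barton–McCombie sequence) with a base too weak for retro-aldol cleavage.

Step 6
Reactants: 8 thionocarbonate
Product: 9 7-acetyl-2,5,5,8a-tetramethyl-4a,5,6,7,8,8a-hexahydronaphthalen-1(4H)-one (trans-fused; C2 acetyl equatorial)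
Conditions: n-Bu3SnH (0.5 M), AIBN (cat.), toluene, 90 °C
Reagents that add atoms: none
Why: Barton–McCombie deoxygenation: the stannyl radical adds to C=S, β-scission gives the secondary C1 radical, and the stannane reduces it; the high stannane concentration should outrun a 1,2-acyl shift toward the C9 carbonyl (Dowd–Beckwith pathway), and C2 is not touched.

Step 7
Reactants: 9 diketone
Product: 10 4,4,7,8a-tetramethyl-8-oxo-1,2,3,4,4a,5,8,8a-octahydronaphthalen-2-yl acetate (C2 acetate equatorial and trans to the C10 methyl)
Conditions: mCPBA, NaHCO3, CH2Cl2, rt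
Reagents that add atoms: 3-chloroperoxybenzoic acid, OOC(=O)c1cccc(Cl)c1
Why: Baeyer–Villiger oxidation in which the secondary C2 carbon migrates in preference to methyl with retention, turning the equatorial acetyl group into the equatorial acetate; the electron-poor ring-B enone should be inert to the peracid, as the enone of carvone is.

Step 8
Reactants: 10 enone acetate
Product: 11 ring-B dienyl triflate (C9 triflate; C8=C9 and C6=C7 double bonds; C2 acetate)
Conditions: Tf2O, 2,6-di-tert-butyl-4-methylpyridine, CH2Cl2, 0 °C to rt
Reagents that add atoms: trifluoromethanesulfonic anhydride, O=S(=O)(OS(=O)(=O)C(F)(F)F)C(F)(F)F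
Why: O-Triflation of the enone followed by loss of a C6 proton gives the homoannular dienyl triflate, the only one possible because C10 is quaternary, under conditions that tolerate the acetate.

Step 9
Reactants: 12 (E)-3-methylpent-2-en-4-yn-1-ol
Product: 13 (E)-3-methylpenta-2,4-dien-1-ol
Conditions: H2 (1 atm), Pd/CaCO3 poisoned with Pb(OAc)2 (Lindlar catalyst), quinoline, EtOAc, rt
Reagents that add atoms: none
Why: Lindlar semihydrogenation of the terminal alkyne to the vinyl group should stop at the diene and leave the trisubstituted alkene geometry intact.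

Step 10
Reactants: 13 dienol
Product: 14 [(2R,3R)-3-ethenyl-3-methyloxiran-2-yl]methanol
Conditions: Ti(OiPr)4 (10 mol %), D-(−)-diethyl tartrate (12 mol %), t-BuOOH, 4 Å molecular sieves, CH2Cl2, −20 °C
Reagents that add atoms: tert-butyl hydroperoxide, CC(C)(C)OO
Why: Sharpless asymmetric epoxidation of the (E)-trisubstituted allylic alcohol; with the D-tartrate the oxygen is delivered to the face that gives the (2R,3R)-epoxide (reagent control, the mirror image of the outcome known for geraniol with the L-tartrate), which fixes the future C13, and the distal vinyl group is not epoxidised.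

Step 11
Reactants: 14 epoxy alcohol
Product: 15 (S)-3-methylpent-4-ene-1,3-diol
Conditions: NaAlH2(OCH2CH2OCH3)2, THF, 0 °C; aqueous potassium sodium tartrate work-up
Reagents that add atoms: none
Why: Hydroxyl-directed hydride delivery from the alkoxyaluminate to C2 of the 2,3-epoxy alcohol opens the epoxide regioselectively to the 1,3-diol and leaves the tertiary C–O stereocentre untouched.

Step 12
Reactants: 15 diol
Product: 16 (S)-5-iodo-3-methylpent-1-en-3-ol
Conditions: PPh3, iodine, imidazole, CH2Cl2, 0 °C
Reagents that add atoms: iodine, [I][I]
Why: Appel-type iodination is selective for the primary hydroxyl, since the tertiary allylic alcohol does not form an oxyphosphonium salt under these buffered conditions.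

Step 13
Reactants: 16 iodo alcohol
Product: 17 (S)-[(5-iodo-3-methylpent-1-en-3-yl)oxy]trimethylsilane
Conditions: Me3SiCl, imidazole, DMF, 0 °C to rt
Reagents that add atoms: chlorotrimethylsilane, C[Si](C)(C)Cl
Why: Silylation of the tertiary alcohol gives a trimethylsilyl ether that tolerates organozinc formation and cross-coupling and is removed together with the acetate in step 16.

Step 14
Reactants: 11 dienyl triflate; 17 silyl ether iodide
Product: 19 C9-alkylated homoannular diene (C8=C9 and C6=C7; C2 acetate; C13 trimethylsilyl ether), via alkylzinc iodide 18 (not isolated)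
Conditions: 17, Zn dust, LiCl, THF, 40 °C; then 11, Pd(dppf)Cl2 (5 mol %), THF, 50 °C
Reagents that add atoms: zinc, [Zn]
Why: Zinc insertion into the primary iodide gives the alkylzinc iodide, which undergoes Negishi sp2–sp3 coupling with the dienyl triflate to form C9–C11; the bidentate ferrocenyl phosphine favours reductive elimination over β-hydride elimination, and acetate and silyl ether are inert.

Step 15
Reactants: 19 diene
Product: 20 C7=C8 alkene with C9–H (C2 acetate; C13 trimethylsilyl ether; side chain cis to the C10 methyl)
Conditions: H2 (50 atm), (naphthalene)Cr(CO)3 (20 mol %), acetone, 45 °C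
Reagents that add atoms: none
Why: Arene–Cr(CO)3 complexes hydrogenate cisoid 1,3-dienes by 1,4-addition only, so the homoannular diene should give the C7=C8 alkene while the vinyl group is left alone; both hydrogens come from the chromium-bound face, the one opposite the angular C10 methyl, which sets C9–H anti to that methyl and the side chain equatorial.

Step 16
Reactants: 20 acetate silyl ether
Product: 21 (2R,4aR,8R,8aR)-8-[(3S)-3-hydroxy-3-methylpent-4-en-1-yl]-4,4,7,8a-tetramethyl-1,2,3,4,4a,5,8,8a-octahydronaphthalen-2-ol
Conditions: K2CO3, MeOH, rt
Reagents that add atoms: none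
Why: Methanolysis cleaves the secondary acetate (transesterification) and the tertiary trimethylsilyl ether in one operation without touching the alkenes.

Step 17
Reactants: 21 diol; 22 3-methylbut-2-enoic acid
Product: 23 (2R,4aR,8R,8aR)-8-[(3S)-3-hydroxy-3-methylpent-4-en-1-yl]-4,4,7,8a-tetramethyl-1,2,3,4,4a,5,8,8a-octahydronaphthalen-2-yl 3-methylbut-2-enoate (CNP0252389.1)
Conditions: DCC, DMAP (cat.), CH2Cl2, 0 °C to rt
Reagents that add atoms: none
Why: Steglich esterification acylates the equatorial secondary C2 alcohol while the tertiary allylic C13 alcohol is too hindered to react, and carbodiimide activation avoids the ketene pathway that can deconjugate the 3-methylbut-2-enoyl group.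

**Compound list**
1 | (S)-(+)-carvone | O=C1C(C)=CC[C@H](C(C)=C)C1 | starting material
2 | (5S,6R)-2,6-dimethyl-5-(prop-1-en-2-yl)cyclohex-2-en-1-one | O=C1C(C)=CC[C@H](C(C)=C)[C@H]1C | intermediate
3 | (5R,6S)-6-(hydroxymethyl)-2,6-dimethyl-5-(prop-1-en-2-yl)cyclohex-2-en-1-one | O=C1C(C)=CC[C@H](C(C)=C)[C@@]1(C)CO | intermediate
4 | (1S,6R)-1,3-dimethyl-2-oxo-6-(prop-1-en-2-yl)cyclohex-3-ene-1-carbaldehyde | O=C1C(C)=CC[C@H](C(C)=C)[C@@]1(C)C=O | intermediate
5 | methyl vinyl ketone (but-3-en-2-one) | CC(=O)C=C | starting material
6 | iron enolate of the Giese adduct, drawn as the free enolate anion | O=C1C(C)=CC[C@H](C(C)(C)CC=C(C)[O-])[C@@]1(C)C=O | intermediate (not isolated)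
7 | 7-acetyl-8-hydroxy-2,5,5,8a-tetramethyl-4a,5,6,7,8,8a-hexahydronaphthalen-1(4H)-one (trans-fused; C1 hydroxyl axial; C2 acetyl equatorial) | O=C1C(C)=CC[C@@H]2C(C)(C)C[C@@H](C(C)=O)[C@@H](O)[C@@]12C | intermediate
8 | O-phenyl thionocarbonate of 7 at the C1 oxygen | O=C1C(C)=CC[C@@H]2C(C)(C)C[C@@H](C(C)=O)[C@@H](OC(=S)Oc3ccccc3)[C@@]12C | intermediate
9 | 7-acetyl-2,5,5,8a-tetramethyl-4a,5,6,7,8,8a-hexahydronaphthalen-1(4H)-one (trans-fused; acetyl equatorial) | O=C1C(C)=CC[C@@H]2C(C)(C)C[C@@H](C(C)=O)C[C@@]12C | intermediate
10 | 4,4,7,8a-tetramethyl-8-oxo-1,2,3,4,4a,5,8,8a-octahydronaphthalen-2-yl acetate (acetate equatorial; trans to the angular methyl) | O=C1C(C)=CC[C@@H]2C(C)(C)C[C@@H](OC(C)=O)C[C@@]12C | intermediate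
11 | dienyl triflate of 10 (C9 triflate; C8=C9 and C6=C7) | O=S(=O)(OC1=C(C)C=C[C@@H]2C(C)(C)C[C@@H](OC(C)=O)C[C@@]12C)C(F)(F)F | intermediate
12 | (E)-3-methylpent-2-en-4-yn-1-ol | C#C/C(C)=C/CO | starting material
13 | (E)-3-methylpenta-2,4-dien-1-ol | C=C/C(C)=C/CO | intermediate
14 | [(2R,3R)-3-ethenyl-3-methyloxiran-2-yl]methanol | C=C[C@@]1(C)O[C@@H]1CO | intermediate
15 | (S)-3-methylpent-4-ene-1,3-diol | C=C[C@@](C)(O)CCO | intermediate
16 | (S)-5-iodo-3-methylpent-1-en-3-ol | C=C[C@@](C)(O)CCI | intermediate
17 | (S)-[(5-iodo-3-methylpent-1-en-3-yl)oxy]trimethylsilane | C=C[C@@](C)(O[Si](C)(C)C)CCI | intermediate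
18 | alkylzinc iodide from 17 | C=C[C@@](C)(O[Si](C)(C)C)CC[Zn]I | intermediate (not isolated)
19 | C9-alkylated homoannular diene (C2 acetate; C13 trimethylsilyl ether) | C=C[C@@](C)(O[Si](C)(C)C)CCC1=C(C)C=C[C@@H]2C(C)(C)C[C@@H](OC(C)=O)C[C@@]12C | intermediate
20 | C7=C8 alkene with C9–H (C2 acetate; C13 trimethylsilyl ether; side chain cis to the angular methyl) | C=C[C@@](C)(O[Si](C)(C)C)CC[C@@H]1C(C)=CC[C@@H]2C(C)(C)C[C@@H](OC(C)=O)C[C@@]12C | intermediate
21 | (2R,4aR,8R,8aR)-8-[(3S)-3-hydroxy-3-methylpent-4-en-1-yl]-4,4,7,8a-tetramethyl-1,2,3,4,4a,5,8,8a-octahydronaphthalen-2-ol | C=C[C@@](C)(O)CC[C@@H]1C(C)=CC[C@@H]2C(C)(C)C[C@@H](O)C[C@@]12C | intermediate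
22 | 3-methylbut-2-enoic acid | CC(C)=CC(=O)O | starting material
23 | (2R,4aR,8R,8aR)-8-[(3S)-3-hydroxy-3-methylpent-4-en-1-yl]-4,4,7,8a-tetramethyl-1,2,3,4,4a,5,8,8a-octahydronaphthalen-2-yl 3-methylbut-2-enoate | C=C[C@@](C)(O)CC[C@@H]1C(C)=CC[C@@H]2C(C)(C)C[C@@H](OC(=O)C=C(C)C)C[C@@]12C | target

**Step count and risks**
Total steps: 17. Longest linear sequence: 12 steps (steps 1–8 and 14–17, from (S)-carvone); the side-chain branch is steps 9–13.

Step 4 (key step). What may go wrong: the iron enolate may be protonated before it reaches the aldehyde, giving reductive coupling without ring closure, or the β-keto aldehyde may lose its formyl group in the alcoholic reducing medium. Fallback: the two bond formations are separated and the aldehyde is kept out of the radical step. The route sets out from alcohol 3. The same iron-hydride reductive olefin–enone coupling with 5 (Fe(acac)3, PhSiH3, EtOH/ethylene glycol) now forms only the C3–C4 bond and should give the hydroxymethyl diketone F1. Dess–Martin oxidation gives the keto aldehyde F2. A reversible amine-mediated intramolecular aldol (pyrrolidine, AcOH) then closes C1–C2 under thermodynamic control to the six-membered ring, and the route is rejoined at 7.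

Step 6. What may go wrong: E1cB loss of the activated C1 oxygen (β to the acetyl group) during or after thioacylation, or a 1,2-acyl shift of the C1 radical toward the C9 carbonyl with ring expansion. Fallback: the oxygen is removed by elimination and conjugate reduction instead of by a radical. Setting out from 7, acid-catalysed dehydration (p-TsOH, benzene, reflux) should give the enedione F3. Catecholborane then reduces only the ring-A enone, which can reach the s-cis conformation, while the ring-B cyclohexenone is locked s-trans and is left alone. Protonation of the boron enolate under equilibrating conditions places the acetyl group equatorial, and the route is rejoined at 9.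

Step 15. What may go wrong: slow or absent complexation of the hindered diene (fully substituted at C9) to chromium, leading to no reaction or to double-bond migration. Fallback: the 1,4-reduction is done by electron transfer after deprotection. Setting out from 19, methanolysis (K2CO3, MeOH) gives the diene diol F4. Dissolving-metal reduction (Li, liquid NH3, THF, t-BuOH, −78 °C) then reduces the homoannular diene in the 1,4-sense; protonation of the allyl anion at C9 from the face opposite the angular methyl puts the side chain equatorial. The isolated vinyl group and the tertiary allylic alkoxide should survive, and the route is rejoined at 21.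

**Further compounds**
F1 | step 4 | 6-(hydroxymethyl)-2,6-dimethyl-5-(2-methyl-5-oxohexan-2-yl)cyclohex-2-en-1-one (configuration as in 3) | O=C1C(C)=CC[C@H](C(C)(C)CCC(C)=O)[C@@]1(C)CO
F2 | step 4 | 1,3-dimethyl-6-(2-methyl-5-oxohexan-2-yl)-2-oxocyclohex-3-ene-1-carbaldehyde (configuration as in 4) | O=C1C(C)=CC[C@H](C(C)(C)CCC(C)=O)[C@@]1(C)C=O
F3 | step 6 | 7-acetyl-2,5,5,8a-tetramethyl-4a,5,6,8a-tetrahydronaphthalen-1(4H)-one (trans-fused) | O=C1C(C)=CC[C@@H]2C(C)(C)CC(C(C)=O)=C[C@@]12C
F4 | step 15 | diene diol from 19 (C2 hydroxyl; C13 hydroxyl; C8=C9 and C6=C7) | C=C[C@@](C)(O)CCC1=C(C)C=C[C@@H]2C(C)(C)C[C@@H](O)C[C@@]12C
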